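## The problem

The target 27 is a 2,3-dihydro-4H-furo[3,2-c]pyran-4-one. Ring A (O1, C2, C3, C3a, C7a) is fused through C3a–C7a to ring B, a 2-pyranone (C3a, C4, O5, C6, C7, C7a). The core carries three arms: a catechol on C2, a second 4-hydroxy-2-pyranone (ring C, joined through C6') on C3, and an (E)-4-hydroxystyryl group on C6.

C2 and C3 are the only stereocentres, trans and both S. Trans is the thermodynamic arrangement, so either centre can correct the other, but the absolute configuration has to be brought in early and then defended. The defence is the hard part. H–C3 sits alpha to an acyl-type group in every intermediate, and once ring B exists O1 is the oxygen of a vinylogous carboxylate. Deprotonation at C3 would therefore open ring A by beta-elimination and erase both centres, and the benzylic C2–O1 bond can ionise in strong acid.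

The free catechol and the acidic 4-hydroxypyranone are sensitive to oxidation and base, both lactones are opened by hydroxide, and the styrylpyranone is an extended acceptor. The feature that invites the key step is ring B itself: C7a–C7 and O5–C6 flank the two-carbon unit C6–C7, C6 bears the conjugated arm, C4 is a carboxyl carbon on C3a, and C7a is a vinylic CH cis to it. This is the pattern left when an alkyne is stitched between a carboxyl group and its cis beta C–H bond. Because C7 carries only hydrogen, the alkyne needs a removable placeholder there, and the orientation of its insertion becomes the central selectivity question.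

## Retrosynthesis

**27 ⇒ 26.** The three O–Si bonds are cut last. Buffered fluoride is the one reagent that touches neither lactone nor the C3–H/O1 pair. Triisopropylsilyl ethers are chosen over tert-butyldimethylsilyl ethers because the aryl ethers must survive hydroperoxide (step 4), an amide base (steps 6, 14) and carbonate in hot DMF (step 12). The forward step must never generate an unbuffered phenoxide.

**26 ⇒ 25 ⇒ 23 + 24.** Ring C is cut at O1'–C2' (lactone) and at C5'–C6'. This returns an N-methoxy-N-methylamide on C3 (23) and the acetoacetate equivalent 24. Attaching a finished ring C to C3 instead would create the C3 stereocentre late, and carrying ring C through the rhodium step would add an acidic enol and two more C–H bonds next to a directing oxygen. The amide needs no deprotection or activation after ring B is in place, and of all acyl groups it makes H–C3 least acidic. The forward reaction must acylate a lithium dienolate at −78 °C faster than it deprotonates C3, and must close the pyranone without base; thermolysis of keto-dioxinone 25 does the latter.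

**23 ⇒ 22.** The C7–H bond is traced back to C7–SiMe3. The silyl group lets the key step use an internal alkyne, since terminal alkynes do not survive silver-mediated oxidative annulation. It sits on the most electron-rich carbon of ring B, where ipso-protonation is easy.

**22 ⇒ 15 + 21 (key disconnection).** C7a–C7 and O5–C6 are cut, dissolving ring B into the dihydrofuran-3-carboxylic acid 15 and the silylated enyne 21. Against building ring B by condensation on a 6-methylpyranone, this cut brings the styryl arm in without base and leaves ring A, with both stereocentres, finished beforehand. The precursors are a monocyclic acid with one cis beta C–H bond and a four-carbon enyne. The forward reaction must place the styryl-bearing alkyne carbon on oxygen and the silylated carbon on C7a, and must leave the two sp3 centres alone.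

**21 ⇒ 19 + 20; 19 ⇒ 18 ⇒ 16.** The enyne is cut at the alkyne–alkene bond (Sonogashira) into bromostyrene 19 and silylacetylene 20. Compound 19 comes from 4-hydroxycinnamic acid 16 by silylation to 18 and bromodecarboxylation, which carries the E geometry through.

**15 ⇒ 14 ⇒ 12 ⇒ 11.** The acid is freed from allyl ester 14 under neutral palladium conditions; hydrolysis of a beta-alkoxyacrylate would need hydroxide. Ring A is then opened at the enol ether (O1–C7a in target numbering) and the oxygen re-attached to the carboxyl carbon. This is the reverse of an acyl-lactone (Korte) ring switch and gives formyl lactone 12, whose C3a–C7a bond is cut to lactone 11 and a formate. The forward sequence needs selective enolisation of the lactone CH2 and an acid-catalysed alcoholysis that leaves the C4 acyl group intact. The amide is inert there, where an ester would scramble in allyl alcohol.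

**11 ⇒ 9 ⇒ 7.** The amide returns to paraconic acid 9 and from there to the auxiliary-bearing lactone 7. This is a two-step acyl exchange that fixes the acyl group for the rest of the route.

**7 ⇒ 5 + 2; 5 ⇒ 3 + 4; 2 ⇒ 1.** The C2–C3 bond of the target is cut by an aldol between succinyl imide 5 and aldehyde 2. The syn aldol adduct lactonises to the trans lactone, so one reaction sets both centres and their trans relation with a predictable absolute sense. Compound 5 comes from oxazolidinone 3 and acid chloride 4, and 2 from 3,4-dihydroxybenzaldehyde 1.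

## Roads not taken

**Alternative 1:** The cut is C3–C3a, made forward by a 1,2-shift. The trivalent iodine reagent PhI(OAc)2 in acidic trimethyl orthoformate attacks the CH2 carbon of pyranopyrandione A2. The ring-fusion carbon migrates from the ketone carbon to that CH2 carbon, the six-membered ketone ring contracts to ring A, and the old ketone carbon becomes the methyl ester of A1.

- Merits: the bicycle with a trans ester at C3 is formed from a single stereocentre in one step, and A2 is a few steps from simple pyranone and cinnamate building blocks.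
- Weak points: an enantiopure A2 depends on a reversible oxa-Michael ring closure, so C2 is at risk before and during the acidic oxidation. An electron-rich aryl group can migrate in place of the ring carbon. A1 carries only a methyl group on C6, so the styryl arm would need a base-mediated condensation on a compound whose H–C3 is alpha to an ester and beta to O1. The ester would then have to be saponified next to ring B.
- Comparison: Alternative 1 reaches the bicycle in roughly half the steps and sets the trans relation internally. The chosen plan sets against this an auxiliary-controlled absolute configuration and a styryl arm that arrives with ring B without base.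

**Alternative 2:** The cuts are O1–C7a and C3a–C4. Forward, divalent palladium (PdCl2(MeCN)2 with CuCl2 under CO in methanol) triggers 5-endo-dig attack of the hydroxyl of alkynol A4 on the alkyne, and the vinylpalladium is methoxycarbonylated to give A3.

- Merits: C3 carries a silyloxymethyl group throughout, so there is no acidic H–C3 and the stereocentres are safe. In this respect it is better than the chosen plan.
- Weak points: after A3, ring B still needs oxidation of a secondary silyl ether and enol-lactonisation, and ring C needs the primary alcohol raised to an acid and extended. This means about ten further steps with five silyl ethers of three kinds to tell apart. The oxidative Pd/Cu/CO medium also meets an electron-rich styrene.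
- Comparison: the chosen plan answers the stereochemical safety of Alternative 2 with the least acidic acyl group (the amide) and with base-free steps after ring B. It is shorter and more convergent.

**Alternative 3:** The cuts are C3–C3a, C2–C3 and O1–C2. Forward, styrylpyranone A6 condenses with pyranone aldehyde A7 (Knoevenagel). The ylide from sulfonium salt A8 adds to the exocyclic carbon, and the enolate oxygen displaces the sulfide to close ring A, giving A5.

- Merits: this is the most convergent road and clearly the shortest. Ring A and both stereocentres form in one flask, with rings B and C arriving intact.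
- Weak points: the absolute configuration would rest on a chiral sulfide or catalyst with no track record on this acceptor class. Knoevenagel adducts of 4-hydroxypyranones readily take up a second pyranone. The enolate can close through either oxygen (linear or angular fusion). A7 is a fragile aldehyde, and the methoxymethyl ether needs acid at the end.
- Comparison: the chosen plan is much longer. It sets against this a predictable enantiocontrol and an unambiguous ring fusion, because ring B is built onto a defined acid.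

Key step: step 12

Remark: TIPS = triisopropylsilyl; compounds 3, 4, 20 and 24 are taken as purchased; 12 is drawn as its chelated Z enol, the tautomer expected to dominate.
Remark: metal-bound and ionic species (enolates, aldolates, tetrahedral adducts, rhodacycles) and the transient acylketene of step 15 are described in the Why lines; the numbered "via" compounds are the neutral intermediates on which a later reagent or the work-up acts.

## Route

Step 1
Reactants: 1 3,4-dihydroxybenzaldehyde
Product: 2 3,4-bis(TIPSO)benzaldehyde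
Conditions: TIPSCl (2.3 equiv), imidazole, DMF, rt
Reagents that add atoms: chloro(triisopropyl)silane, CC(C)[Si](Cl)(C(C)C)C(C)C
Why: Standard silylation of phenols; the bulkier silyl group is chosen so that the aryl ethers survive hydroperoxide, amide bases and hot DMF later on.

Step 2
Reactants: 3 (4S)-4-benzyl-1,3-oxazolidin-2-one; 4 methyl 4-chloro-4-oxobutanoate
Product: 5 methyl 4-[(4S)-4-benzyl-2-oxo-1,3-oxazolidin-3-yl]-4-oxobutanoate
Conditions: n-BuLi, THF, −78 °C; then 4, −78 to 0 °C
Reagents that add atoms: none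
Why: N-acylation of the lithiated oxazolidinone by the acid chloride, which is far more electrophilic than the methyl ester.

Step 3
Reactants: 5 methyl 4-[(4S)-4-benzyl-2-oxo-1,3-oxazolidin-3-yl]-4-oxobutanoate; 2 3,4-bis(TIPSO)benzaldehyde
Product: 7 (4S)-4-benzyl-3-{[(2S,3S)-2-[3,4-bis(TIPSO)phenyl]-5-oxooxolan-3-yl]carbonyl}-1,3-oxazolidin-2-one, via syn-aldol adduct 6 (not isolated)
Conditions: Bu2BOTf, iPr2NEt, CH2Cl2, −78 to 0 °C; 2, −78 to 0 °C; pH 7 buffer, MeOH, H2O2, 0 °C; then PPTS (cat.), toluene, 60 °C
Reagents that add atoms: none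
Why: Evans syn aldol: the imide is enolised selectively to its Z boron enolate, which reacts through a chair transition state on the face away from the benzyl group of the auxiliary, setting both new centres (3S,4S in 6); the hydroxyl then closes on the methyl ester (5-exo-trig lactonisation), and syn in the chain becomes trans on the ring.

Step 4
Reactants: 7 (4S)-4-benzyl-3-{[(2S,3S)-2-[3,4-bis(TIPSO)phenyl]-5-oxooxolan-3-yl]carbonyl}-1,3-oxazolidin-2-one
Product: 9 (2S,3S)-2-[3,4-bis(TIPSO)phenyl]-5-oxooxolane-3-carboxylic acid, via peroxy acid 8 (not isolated)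
Conditions: LiOH, H2O2, THF/H2O, 0 °C; Na2SO3; 1 M HCl to pH 3
Reagents that add atoms: hydrogen peroxide (as LiOOH), OO
Why: Hydroperoxide attacks the exocyclic imide carbonyl selectively and sulfite reduces the peroxy acid; any lactone opened by hydroxide recloses on acidification, and the carboxylate formed protects H–C3 from enolisation.

Step 5
Reactants: 9 (2S,3S)-2-[3,4-bis(TIPSO)phenyl]-5-oxooxolane-3-carboxylic acid
Product: 11 (2S,3S)-2-[3,4-bis(TIPSO)phenyl]-N-methoxy-N-methyl-5-oxooxolane-3-carboxamide, via acyl imidazole 10 (not isolated)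
Conditions: CDI, CH2Cl2, rt; then MeNHOMe·HCl, rt
Reagents that add atoms: N,O-dimethylhydroxylamine hydrochloride, CNOC.Cl; 1,1'-carbonyldiimidazole (supplies the imidazolyl group of 10), O=C(n1ccnc1)n1ccnc1
Why: Amide formation through the acyl imidazole under conditions too weakly basic to enolise the activated acid; the amine reacts at the acyl imidazole much faster than at the lactone.

Step 6
Reactants: 11 (2S,3S)-2-[3,4-bis(TIPSO)phenyl]-N-methoxy-N-methyl-5-oxooxolane-3-carboxamide
Product: 12 (2S,3S,4Z)-2-[3,4-bis(TIPSO)phenyl]-4-(hydroxymethylidene)-N-methoxy-N-methyl-5-oxooxolane-3-carboxamide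
Conditions: LiN(iPr)2 (1.2 equiv), THF, −78 °C; CF3CH2OCHO, −78 °C; aq NH4Cl
Reagents that add atoms: 2,2,2-trifluoroethyl formate, O=COCC(F)(F)F
Why: Claisen-type formylation of a lactone enolate; the lactone CH2 is the more acidic and more accessible position than the tertiary C–H alpha to the amide, so the enolate that could expel the lactone oxygen is not formed.

Step 7
Reactants: 12 (2S,3S,4Z)-2-[3,4-bis(TIPSO)phenyl]-4-(hydroxymethylidene)-N-methoxy-N-methyl-5-oxooxolane-3-carboxamide
Product: 14 prop-2-en-1-yl (4S,5S)-5-[3,4-bis(TIPSO)phenyl]-4-[methoxy(methyl)carbamoyl]-4,5-dihydrofuran-3-carboxylate, via 2-allyloxy acetal 13 (not isolated)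
Conditions: CSA (10 mol %), allyl alcohol, 40 °C; then toluene, 80 °C (allyl alcohol distilled off)
Reagents that add atoms: prop-2-en-1-ol, C=CCO
Why: Korte acyl-lactone rearrangement: acid-catalysed alcoholysis opens the formyl-activated lactone, the freed benzylic hydroxyl closes on the formyl carbon (5-exo-trig) to acetal 13, and loss of allyl alcohol gives the conjugated enol ether; the amide is inert to acidic alcohol and the two sp3 centres are not involved.

Step 8
Reactants: 14 prop-2-en-1-yl (4S,5S)-5-[3,4-bis(TIPSO)phenyl]-4-[methoxy(methyl)carbamoyl]-4,5-dihydrofuran-3-carboxylate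
Product: 15 (4S,5S)-5-[3,4-bis(TIPSO)phenyl]-4-[methoxy(methyl)carbamoyl]-4,5-dihydrofuran-3-carboxylic acid
Conditions: Pd(PPh3)4 (5 mol %), N-methylaniline, THF, rt
Reagents that add atoms: none
Why: Tsuji–Trost deallylation: zerovalent palladium ionises the allyl ester and the weakly nucleophilic aniline takes up the allyl group, so the acid is freed without hydroxide and without amine addition to the alkoxyacrylate.

Step 9
Reactants: 16 (E)-4-hydroxycinnamic acid
Product: 18 (E)-3-[4-(TIPSO)phenyl]prop-2-enoic acid, via silyl ester 17 (not isolated)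
Conditions: TIPSCl (2.3 equiv), imidazole, DMF, rt; then AcOH, THF, H2O, rt
Reagents that add atoms: chloro(triisopropyl)silane, CC(C)[Si](Cl)(C(C)C)C(C)C
Why: Double silylation followed by selective hydrolysis of the much more labile silyl ester, leaving the aryl silyl ether.

Step 10
Reactants: 18 (E)-3-[4-(TIPSO)phenyl]prop-2-enoic acid
Product: 19 (E)-1-(2-bromoethenyl)-4-(TIPSO)benzene
Conditions: NBS, Et3N (10 mol %), CH2Cl2, rt
Reagents that add atoms: N-bromosuccinimide, O=C1CCC(=O)N1Br
Why: Catalytic Hunsdiecker bromodecarboxylation: the carboxylate of an electron-rich cinnamic acid is brominated at the alpha carbon and loses CO2 from the benzylic cation, which should give the E vinyl bromide.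

Step 11
Reactants: 19 (E)-1-(2-bromoethenyl)-4-(TIPSO)benzene; 20 ethynyl(trimethyl)silane
Product: 21 (E)-trimethyl{4-[4-(TIPSO)phenyl]but-3-en-1-yn-1-yl}silane
Conditions: PdCl2(PPh3)2 (2 mol %), CuI (4 mol %), Et3N, THF, rt
Reagents that add atoms: none
Why: Sonogashira coupling of a vinyl bromide, which proceeds with retention of the alkene geometry.

Step 12
Reactants: 15 (4S,5S)-5-[3,4-bis(TIPSO)phenyl]-4-[methoxy(methyl)carbamoyl]-4,5-dihydrofuran-3-carboxylic acid; 21 (E)-trimethyl{4-[4-(TIPSO)phenyl]but-3-en-1-yn-1-yl}silane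
Product: 22 (2S,3S)-2-[3,4-bis(TIPSO)phenyl]-N-methoxy-N-methyl-4-oxo-6-{(E)-2-[4-(TIPSO)phenyl]ethenyl}-7-(trimethylsilyl)-2,3-dihydro-4H-furo[3,2-c]pyran-3-carboxamide
Conditions: [Cp*RhCl2]2 (2.5 mol %), Ag2CO3 (1.0 equiv), 21 (1.5 equiv), 4 Å MS, dry DMF, 100 °C, argon
Reagents that add atoms: none
Why: The carboxylate of 15 binds trivalent rhodium and the cis vinylic C–H bond at C2 of the dihydrofuran (C7a of the product) is cleaved by concerted metalation–deprotonation to a five-membered rhodacycle. Alkyne 21 inserts into the Rh–C7a bond and C–O reductive elimination from the seven-membered rhodacycle closes ring B, a formal [4+2] annulation in which the lactone C–O bond forms last, after which Ag2CO3 returns monovalent rhodium to the trivalent state. The closest known reaction is the Cp*Rh-catalysed oxidative annulation of acrylic acids with internal alkynes to 2-pyranones. No stereocentre is formed; C2 and C3 are spectators, and the amide keeps H–C3 too weakly acidic for carbonate. Site selectivity is built in, since the acid has a single beta C–H bond, and it is the oxygen-flanked one that metalates most readily. The selectivity that has to be won is the orientation of insertion: conjugated enynes insert into Cp*Rh–carbon bonds with the alkene-bearing carbon on the metal, which places the styryl carbon on O5, and the carbon that becomes C7 meets only the lone pairs of O1, so the silyl group is not pushed away from it as it would be by a peri C–H bond in a benzoic acid. Silicon on its own prefers the metal-bound carbon, so this contest is the main risk and is treated below. The E alkene has no allylic hydrogen cis to the alkyne, which rules out 1,4-rhodium migration, and dry conditions limit silver-induced cleavage of the alkynyl C–Si bond.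

Step 13
Reactants: 22 (2S,3S)-2-[3,4-bis(TIPSO)phenyl]-N-methoxy-N-methyl-4-oxo-6-{(E)-2-[4-(TIPSO)phenyl]ethenyl}-7-(trimethylsilyl)-2,3-dihydro-4H-furo[3,2-c]pyran-3-carboxamide
Product: 23 (2S,3S)-2-[3,4-bis(TIPSO)phenyl]-N-methoxy-N-methyl-4-oxo-6-{(E)-2-[4-(TIPSO)phenyl]ethenyl}-2,3-dihydro-4H-furo[3,2-c]pyran-3-carboxamide
Conditions: TFA (5 equiv), CH2Cl2, 0 °C
Reagents that add atoms: none
Why: Ipso-protodesilylation: C7 is the electron-rich carbon of the enol lactone, and protonation there gives a cation at C6 that is beta to silicon and delocalised into the silyloxystyryl arm; the aryl silyl ethers and the amide should tolerate brief cold TFA.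

Step 14
Reactants: 23 (2S,3S)-2-[3,4-bis(TIPSO)phenyl]-N-methoxy-N-methyl-4-oxo-6-{(E)-2-[4-(TIPSO)phenyl]ethenyl}-2,3-dihydro-4H-furo[3,2-c]pyran-3-carboxamide; 24 2,2,6-trimethyl-4H-1,3-dioxin-4-one
Product: 25 6-{2-[(2S,3S)-2-[3,4-bis(TIPSO)phenyl]-4-oxo-6-{(E)-2-[4-(TIPSO)phenyl]ethenyl}-2,3-dihydro-4H-furo[3,2-c]pyran-3-yl]-2-oxoethyl}-2,2-dimethyl-4H-1,3-dioxin-4-one
Conditions: 24 (3 equiv), LiN(SiMe3)2 (3 equiv), THF, −78 °C; then 23, −78 to −40 °C; aq NH4Cl at −78 °C
Reagents that add atoms: none
Why: Claisen-type acylation of a vinylogous ester enolate by an N-methoxy-N-methylamide: the lithium dienolate of 24 attacks through its gamma carbon and the chelated tetrahedral adduct persists until the quench, so no enolisable diketone meets base; at −78 °C addition should outrun both removal of H–C3 and attack on the deactivated ring B lactone.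

Step 15
Reactants: 25 6-{2-[(2S,3S)-2-[3,4-bis(TIPSO)phenyl]-4-oxo-6-{(E)-2-[4-(TIPSO)phenyl]ethenyl}-2,3-dihydro-4H-furo[3,2-c]pyran-3-yl]-2-oxoethyl}-2,2-dimethyl-4H-1,3-dioxin-4-one
Product: 26 (2S,3S)-2-[3,4-bis(TIPSO)phenyl]-3-(4-hydroxy-2-oxo-2H-pyran-6-yl)-6-{(E)-2-[4-(TIPSO)phenyl]ethenyl}-2,3-dihydro-4H-furo[3,2-c]pyran-4-one
Conditions: toluene, 110 °C
Reagents that add atoms: none
Why: Thermal retro-[4+2] loss of acetone gives an acylketene that is captured by the enol oxygen of the neighbouring ketone, the standard route from keto-dioxinones to 4-hydroxy-2-pyranones; ring C closes without acid or base at C3.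

Step 16
Reactants: 26 (2S,3S)-2-[3,4-bis(TIPSO)phenyl]-3-(4-hydroxy-2-oxo-2H-pyran-6-yl)-6-{(E)-2-[4-(TIPSO)phenyl]ethenyl}-2,3-dihydro-4H-furo[3,2-c]pyran-4-one
Product: 27 (2S,3S)-2-(3,4-dihydroxyphenyl)-3-(4-hydroxy-2-oxo-2H-pyran-6-yl)-6-[(E)-2-(4-hydroxyphenyl)ethenyl]-2,3-dihydro-4H-furo[3,2-c]pyran-4-one
Conditions: Bu4NF (4 equiv), AcOH (4 equiv), THF, 0 °C
Reagents that add atoms: none
Why: Fluoride cleavage of the three aryl silyl ethers, buffered with acetic acid so that neither free phenoxide nor basic fluoride meets the base-labile C3–H/O1 pair.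

## Compound list

1 | 3,4-dihydroxybenzaldehyde | O=Cc1ccc(O)c(O)c1 | starting material
2 | 3,4-bis(triisopropylsilyloxy)benzaldehyde | O=Cc1ccc(O[Si](C(C)C)(C(C)C)C(C)C)c(O[Si](C(C)C)(C(C)C)C(C)C)c1 | intermediate
3 | (4S)-4-benzyl-1,3-oxazolidin-2-one | O=C1OC[C@H](Cc2ccccc2)N1 | starting material
4 | methyl 4-chloro-4-oxobutanoate | COC(=O)CCC(=O)Cl | starting material
5 | methyl 4-[(4S)-4-benzyl-2-oxo-1,3-oxazolidin-3-yl]-4-oxobutanoate | COC(=O)CCC(=O)N1[C@@H](Cc2ccccc2)COC1=O | intermediate
6 | methyl (3S,4S)-3-{[(4S)-4-benzyl-2-oxo-1,3-oxazolidin-3-yl]carbonyl}-4-[3,4-bis(triisopropylsilyloxy)phenyl]-4-hydroxybutanoate | COC(=O)C[C@H](C(=O)N1[C@@H](Cc2ccccc2)COC1=O)[C@H](O)c1ccc(O[Si](C(C)C)(C(C)C)C(C)C)c(O[Si](C(C)C)(C(C)C)C(C)C)c1 | intermediate (not isolated)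
7 | (4S)-4-benzyl-3-{[(2S,3S)-2-[3,4-bis(triisopropylsilyloxy)phenyl]-5-oxooxolan-3-yl]carbonyl}-1,3-oxazolidin-2-one | O=C([C@H]1CC(=O)O[C@@H]1c1ccc(O[Si](C(C)C)(C(C)C)C(C)C)c(O[Si](C(C)C)(C(C)C)C(C)C)c1)N1[C@@H](Cc2ccccc2)COC1=O | intermediate
8 | (2S,3S)-2-[3,4-bis(triisopropylsilyloxy)phenyl]-5-oxooxolane-3-carboperoxoic acid | OOC(=O)[C@H]1CC(=O)O[C@@H]1c1ccc(O[Si](C(C)C)(C(C)C)C(C)C)c(O[Si](C(C)C)(C(C)C)C(C)C)c1 | intermediate (not isolated)
9 | (2S,3S)-2-[3,4-bis(triisopropylsilyloxy)phenyl]-5-oxooxolane-3-carboxylic acid | OC(=O)[C@H]1CC(=O)O[C@@H]1c1ccc(O[Si](C(C)C)(C(C)C)C(C)C)c(O[Si](C(C)C)(C(C)C)C(C)C)c1 | intermediate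
10 | (4S,5S)-5-[3,4-bis(triisopropylsilyloxy)phenyl]-4-(1H-imidazol-1-ylcarbonyl)oxolan-2-one | O=C(n1ccnc1)[C@H]1CC(=O)O[C@@H]1c1ccc(O[Si](C(C)C)(C(C)C)C(C)C)c(O[Si](C(C)C)(C(C)C)C(C)C)c1 | intermediate (not isolated)
11 | (2S,3S)-2-[3,4-bis(triisopropylsilyloxy)phenyl]-N-methoxy-N-methyl-5-oxooxolane-3-carboxamide | CON(C)C(=O)[C@H]1CC(=O)O[C@@H]1c1ccc(O[Si](C(C)C)(C(C)C)C(C)C)c(O[Si](C(C)C)(C(C)C)C(C)C)c1 | intermediate
12 | (2S,3S,4Z)-2-[3,4-bis(triisopropylsilyloxy)phenyl]-4-(hydroxymethylidene)-N-methoxy-N-methyl-5-oxooxolane-3-carboxamide | CON(C)C(=O)[C@H]1/C(=C/O)C(=O)O[C@@H]1c1ccc(O[Si](C(C)C)(C(C)C)C(C)C)c(O[Si](C(C)C)(C(C)C)C(C)C)c1 | intermediate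
13 | prop-2-en-1-yl (4S,5S)-5-[3,4-bis(triisopropylsilyloxy)phenyl]-4-[methoxy(methyl)carbamoyl]-2-(prop-2-en-1-yloxy)oxolane-3-carboxylate (epimers at C2 and C3) | CON(C)C(=O)[C@H]1C(C(=O)OCC=C)C(OCC=C)O[C@@H]1c1ccc(O[Si](C(C)C)(C(C)C)C(C)C)c(O[Si](C(C)C)(C(C)C)C(C)C)c1 | intermediate (not isolated)
14 | prop-2-en-1-yl (4S,5S)-5-[3,4-bis(triisopropylsilyloxy)phenyl]-4-[methoxy(methyl)carbamoyl]-4,5-dihydrofuran-3-carboxylate | CON(C)C(=O)[C@H]1C(C(=O)OCC=C)=CO[C@@H]1c1ccc(O[Si](C(C)C)(C(C)C)C(C)C)c(O[Si](C(C)C)(C(C)C)C(C)C)c1 | intermediate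
15 | (4S,5S)-5-[3,4-bis(triisopropylsilyloxy)phenyl]-4-[methoxy(methyl)carbamoyl]-4,5-dihydrofuran-3-carboxylic acid | CON(C)C(=O)[C@H]1C(C(=O)O)=CO[C@@H]1c1ccc(O[Si](C(C)C)(C(C)C)C(C)C)c(O[Si](C(C)C)(C(C)C)C(C)C)c1 | intermediate
16 | (E)-4-hydroxycinnamic acid | O=C(O)/C=C/c1ccc(O)cc1 | starting material
17 | triisopropylsilyl (E)-3-[4-(triisopropylsilyloxy)phenyl]prop-2-enoate | CC(C)[Si](OC(=O)/C=C/c1ccc(O[Si](C(C)C)(C(C)C)C(C)C)cc1)(C(C)C)C(C)C | intermediate (not isolated)
18 | (E)-3-[4-(triisopropylsilyloxy)phenyl]prop-2-enoic acid | O=C(O)/C=C/c1ccc(O[Si](C(C)C)(C(C)C)C(C)C)cc1 | intermediate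
19 | (E)-1-(2-bromoethenyl)-4-(triisopropylsilyloxy)benzene | Br/C=C/c1ccc(O[Si](C(C)C)(C(C)C)C(C)C)cc1 | intermediate
20 | ethynyl(trimethyl)silane | C#C[Si](C)(C)C | starting material
21 | (E)-trimethyl{4-[4-(triisopropylsilyloxy)phenyl]but-3-en-1-yn-1-yl}silane | C[Si](C)(C)C#C/C=C/c1ccc(O[Si](C(C)C)(C(C)C)C(C)C)cc1 | intermediate
22 | (2S,3S)-2-[3,4-bis(triisopropylsilyloxy)phenyl]-N-methoxy-N-methyl-4-oxo-6-{(E)-2-[4-(triisopropylsilyloxy)phenyl]ethenyl}-7-(trimethylsilyl)-2,3-dihydro-4H-furo[3,2-c]pyran-3-carboxamide | CON(C)C(=O)[C@H]1c2c(c([Si](C)(C)C)c(/C=C/c3ccc(O[Si](C(C)C)(C(C)C)C(C)C)cc3)oc2=O)O[C@@H]1c1ccc(O[Si](C(C)C)(C(C)C)C(C)C)c(O[Si](C(C)C)(C(C)C)C(C)C)c1 | intermediate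
23 | (2S,3S)-2-[3,4-bis(triisopropylsilyloxy)phenyl]-N-methoxy-N-methyl-4-oxo-6-{(E)-2-[4-(triisopropylsilyloxy)phenyl]ethenyl}-2,3-dihydro-4H-furo[3,2-c]pyran-3-carboxamide | CON(C)C(=O)[C@H]1c2c(cc(/C=C/c3ccc(O[Si](C(C)C)(C(C)C)C(C)C)cc3)oc2=O)O[C@@H]1c1ccc(O[Si](C(C)C)(C(C)C)C(C)C)c(O[Si](C(C)C)(C(C)C)C(C)C)c1 | intermediate
24 | 2,2,6-trimethyl-4H-1,3-dioxin-4-one | CC1=CC(=O)OC(C)(C)O1 | starting material
25 | 6-{2-[(2S,3S)-2-[3,4-bis(triisopropylsilyloxy)phenyl]-4-oxo-6-{(E)-2-[4-(triisopropylsilyloxy)phenyl]ethenyl}-2,3-dihydro-4H-furo[3,2-c]pyran-3-yl]-2-oxoethyl}-2,2-dimethyl-4H-1,3-dioxin-4-one | CC1(C)OC(=O)C=C(CC(=O)[C@H]2c3c(cc(/C=C/c4ccc(O[Si](C(C)C)(C(C)C)C(C)C)cc4)oc3=O)O[C@@H]2c2ccc(O[Si](C(C)C)(C(C)C)C(C)C)c(O[Si](C(C)C)(C(C)C)C(C)C)c2)O1 | intermediate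
26 | (2S,3S)-2-[3,4-bis(triisopropylsilyloxy)phenyl]-3-(4-hydroxy-2-oxo-2H-pyran-6-yl)-6-{(E)-2-[4-(triisopropylsilyloxy)phenyl]ethenyl}-2,3-dihydro-4H-furo[3,2-c]pyran-4-one | O=c1cc(O)cc([C@H]2c3c(cc(/C=C/c4ccc(O[Si](C(C)C)(C(C)C)C(C)C)cc4)oc3=O)O[C@@H]2c2ccc(O[Si](C(C)C)(C(C)C)C(C)C)c(O[Si](C(C)C)(C(C)C)C(C)C)c2)o1 | intermediate
27 | (2S,3S)-2-(3,4-dihydroxyphenyl)-3-(4-hydroxy-2-oxo-2H-pyran-6-yl)-6-[(E)-2-(4-hydroxyphenyl)ethenyl]-2,3-dihydro-4H-furo[3,2-c]pyran-4-one (CNP0330607.1) | O=c1cc(O)cc([C@H]2c3c(cc(/C=C/c4ccc(O)cc4)oc3=O)O[C@@H]2c2ccc(O)c(O)c2)o1 | target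

## Step count and least certain steps

Total: 16 steps. Longest linear sequence: 12 steps (steps 1, 3–8, 12–16); the enyne branch (steps 9–11) joins at step 12.

**Step 12 (key step).** The likeliest failure is reversed orientation of the alkyne insertion, with the silicon-bearing carbon staying on rhodium, which would put silicon on C6 and the styryl arm on C7. Silver-induced cleavage of the alkynyl C–Si bond and sluggish insertion of a silylated alkyne are secondary threats. The fallback keeps the carboxylate-directed C–H activation of 15 and the same two bonds, but replaces the alkyne by a carbene precursor whose connectivity fixes the regiochemistry and needs no oxidant. Acid 18 would be converted with oxalyl chloride into (E)-3-[4-(triisopropylsilyloxy)phenyl]prop-2-enoyl chloride F1 and this, with dimethylsulfoxonium methylide (Me3S(O)I, KOtBu, THF), into the keto sulfoxonium ylide F2. Acid 15 and F2 with [Cp*RhCl2]2, catalytic AgSbF6 and NaOAc in dichloroethane at 80 °C should undergo carbene insertion into the Rh–C7a bond, protodemetalation and cyclocondensation of the carboxyl group onto the ketone. This annulation type is known for aryl and alkenyl carboxylic acids. The ylide carbon becomes C7 and the ketone carbon C6, so the route is rejoined directly at 23, without the silyl placeholder and without step 13.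

**Step 14.** The likeliest failure is removal of H–C3 by the dienolate, followed by beta-elimination of O1; this opens ring A and destroys both stereocentres. Conjugate attack of the dienolate on ring B is the second risk. The fallback moves the C–C bond formation from an enolate acylation to a Lewis-acid aldol at the aldehyde level. Amide 23 would be reduced with Cp2Zr(H)Cl in THF to the 3-carbaldehyde F3. Dioxinone 24 would be converted with LiN(iPr)2 and Me3SiCl into the silyl dienol ether F4. A vinylogous Mukaiyama aldol of F3 and F4 (BF3·OEt2, CH2Cl2, −78 °C) would give the hydroxy dioxinone F5 as carbinol epimers, and Dess–Martin oxidation (NaHCO3, CH2Cl2, 0 °C) would return the route to 25.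

**Step 7.** The likeliest failure is acid-induced ionisation of the benzylic C–O bond while the lactone is being opened, leading to epimerisation next to the aryl group or capture by allyl alcohol. Stalling at acetal 13 is the second risk. The fallback installs the allyl ester by alkylation, so that acid only has to close an enol ether and need not transesterify a lactone. Lactone 11 would be opened with LiOH and the carboxylate O-allylated with allyl bromide in DMF to the hydroxy ester F6. Silylation with Et3SiCl and imidazole would give the triethylsilyl ether F7, and formylation of the ester (LiN(iPr)2, CF3CH2OCHO, −78 °C) the formyl ester F8. PPTS in CH2Cl2 would then remove the silyl group and bring about cyclodehydration, rejoining the route at 14 and replacing steps 6 and 7.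

**Step 6.** The likeliest failure is competing deprotonation alpha to the amide, with expulsion of the lactone oxygen (opening to an arylidene succinate). The fallback avoids the enolate: heating 11 with tert-butoxybis(dimethylamino)methane in toluene should give the enaminone F9, and mild aqueous HCl in THF would hydrolyse it to 12.

## Further compounds

F1 | step 12 | (E)-3-[4-(triisopropylsilyloxy)phenyl]prop-2-enoyl chloride | O=C(Cl)/C=C/c1ccc(O[Si](C(C)C)(C(C)C)C(C)C)cc1
F2 | step 12 | (E)-1-[dimethyl(oxo)-λ6-sulfanylidene]-4-[4-(triisopropylsilyloxy)phenyl]but-3-en-2-one | CS(C)(=O)=CC(=O)/C=C/c1ccc(O[Si](C(C)C)(C(C)C)C(C)C)cc1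
F3 | step 14 | (2S,3S)-2-[3,4-bis(triisopropylsilyloxy)phenyl]-4-oxo-6-{(E)-2-[4-(triisopropylsilyloxy)phenyl]ethenyl}-2,3-dihydro-4H-furo[3,2-c]pyran-3-carbaldehyde | O=C[C@H]1c2c(cc(/C=C/c3ccc(O[Si](C(C)C)(C(C)C)C(C)C)cc3)oc2=O)O[C@@H]1c1ccc(O[Si](C(C)C)(C(C)C)C(C)C)c(O[Si](C(C)C)(C(C)C)C(C)C)c1
F4 | step 14 | [(2,2-dimethyl-6-methylidene-6H-1,3-dioxin-4-yl)oxy]trimethylsilane | C=C1C=C(O[Si](C)(C)C)OC(C)(C)O1
F5 | step 14 | 6-{2-hydroxy-2-[(2S,3R)-2-[3,4-bis(triisopropylsilyloxy)phenyl]-4-oxo-6-{(E)-2-[4-(triisopropylsilyloxy)phenyl]ethenyl}-2,3-dihydro-4H-furo[3,2-c]pyran-3-yl]ethyl}-2,2-dimethyl-4H-1,3-dioxin-4-one (carbinol epimers; ring geometry as in 23, the 3R descriptor follows from a priority change) | CC1(C)OC(=O)C=C(CC(O)[C@H]2c3c(cc(/C=C/c4ccc(O[Si](C(C)C)(C(C)C)C(C)C)cc4)oc3=O)O[C@@H]2c2ccc(O[Si](C(C)C)(C(C)C)C(C)C)c(O[Si](C(C)C)(C(C)C)C(C)C)c2)O1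
F6 | step 7 | prop-2-en-1-yl (3S,4S)-4-[3,4-bis(triisopropylsilyloxy)phenyl]-4-hydroxy-3-[methoxy(methyl)carbamoyl]butanoate | C=CCOC(=O)C[C@H](C(=O)N(C)OC)[C@H](O)c1ccc(O[Si](C(C)C)(C(C)C)C(C)C)c(O[Si](C(C)C)(C(C)C)C(C)C)c1
F7 | step 7 | prop-2-en-1-yl (3S,4S)-4-[3,4-bis(triisopropylsilyloxy)phenyl]-3-[methoxy(methyl)carbamoyl]-4-(triethylsilyloxy)butanoate | C=CCOC(=O)C[C@H](C(=O)N(C)OC)[C@H](O[Si](CC)(CC)CC)c1ccc(O[Si](C(C)C)(C(C)C)C(C)C)c(O[Si](C(C)C)(C(C)C)C(C)C)c1
F8 | step 7 | prop-2-en-1-yl (3S,4S)-4-[3,4-bis(triisopropylsilyloxy)phenyl]-2-(hydroxymethylidene)-3-[methoxy(methyl)carbamoyl]-4-(triethylsilyloxy)butanoate (enol form, alkene geometry not defined) | C=CCOC(=O)C(=CO)[C@H](C(=O)N(C)OC)[C@H](O[Si](CC)(CC)CC)c1ccc(O[Si](C(C)C)(C(C)C)C(C)C)c(O[Si](C(C)C)(C(C)C)C(C)C)c1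
F9 | step 6 | (2S,3S,4E)-2-[3,4-bis(triisopropylsilyloxy)phenyl]-4-[(dimethylamino)methylidene]-N-methoxy-N-methyl-5-oxooxolane-3-carboxamide | CON(C)C(=O)[C@H]1/C(=C\N(C)C)C(=O)O[C@@H]1c1ccc(O[Si](C(C)C)(C(C)C)C(C)C)c(O[Si](C(C)C)(C(C)C)C(C)C)c1
A1 | alternative 1 | methyl (2S,3S)-2-(3,4-diacetoxyphenyl)-6-methyl-4-oxo-2,3-dihydro-4H-furo[3,2-c]pyran-3-carboxylate | COC(=O)[C@H]2c3c(cc(C)oc3=O)O[C@@H]2c2ccc(OC(C)=O)c(OC(C)=O)c2
A2 | alternative 1 | (2S)-2-(3,4-diacetoxyphenyl)-7-methyl-2,3-dihydro-4H,5H-pyrano[3,2-c]pyran-4,5-dione | CC1=CC2=C(C(=O)C[C@H](O2)c2ccc(OC(C)=O)c(OC(C)=O)c2)C(=O)O1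
A3 | alternative 2 | methyl (4R,5S)-5-[3,4-bis(tert-butyldimethylsilyloxy)phenyl]-4-[(tert-butyldimethylsilyloxy)methyl]-2-{(E)-2-(tert-butyldimethylsilyloxy)-4-[4-(tert-butyldimethylsilyloxy)phenyl]but-3-en-1-yl}-4,5-dihydrofuran-3-carboxylate | CC(C)(C)[Si](C)(C)OC[C@H]2C(C(=O)OC)=C(CC(O[Si](C)(C)C(C)(C)C)/C=C/c3ccc(O[Si](C)(C)C(C)(C)C)cc3)O[C@@H]2c2ccc(O[Si](C)(C)C(C)(C)C)c(O[Si](C)(C)C(C)(C)C)c2
A4 | alternative 2 | (1S,2R,7E)-1-[3,4-bis(tert-butyldimethylsilyloxy)phenyl]-6-(tert-butyldimethylsilyloxy)-2-[(tert-butyldimethylsilyloxy)methyl]-8-[4-(tert-butyldimethylsilyloxy)phenyl]oct-7-en-3-yn-1-ol | CC(C)(C)[Si](C)(C)OC[C@@H](C#CCC(O[Si](C)(C)C(C)(C)C)/C=C/c1ccc(O[Si](C)(C)C(C)(C)C)cc1)[C@H](O)c1ccc(O[Si](C)(C)C(C)(C)C)c(O[Si](C)(C)C(C)(C)C)c1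
A5 | alternative 3 | (2S,3S)-2-[3,4-bis(tert-butyldimethylsilyloxy)phenyl]-6-{(E)-2-[4-(tert-butyldimethylsilyloxy)phenyl]ethenyl}-3-[4-(methoxymethoxy)-2-oxo-2H-pyran-6-yl]-2,3-dihydro-4H-furo[3,2-c]pyran-4-one | COCOc1cc([C@H]2c3c(cc(/C=C/c4ccc(O[Si](C)(C)C(C)(C)C)cc4)oc3=O)O[C@@H]2c2ccc(O[Si](C)(C)C(C)(C)C)c(O[Si](C)(C)C(C)(C)C)c2)oc(=O)c1
A6 | alternative 3 | 4-hydroxy-6-{(E)-2-[4-(tert-butyldimethylsilyloxy)phenyl]ethenyl}-2H-pyran-2-one | O=c1cc(O)cc(/C=C/c2ccc(O[Si](C)(C)C(C)(C)C)cc2)o1
A7 | alternative 3 | 4-(methoxymethoxy)-2-oxo-2H-pyran-6-carbaldehyde | COCOc1cc(C=O)oc(=O)c1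
A8 | alternative 3 | {[3,4-bis(tert-butyldimethylsilyloxy)phenyl]methyl}dimethylsulfonium bromide | C[S+](C)Cc1ccc(O[Si](C)(C)C(C)(C)C)c(O[Si](C)(C)C(C)(C)C)c1.[Br-]
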